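## The problem

Compound 19 is a 2,3-dihydrobenzofuran: benzene ring A is fused through C3a and C7a to dihydrofuran ring B (O1, C2, C3). C2 carries a 1-formylvinyl group (Cα is its alkene carbon bonded to C2), the C3 oxygen carries a 3-methylbutanoate, and C5 carries a 1-acyloxyethyl group esterified with (R)-2-methylbutanoic acid. Of the four stereocentres, C2 (R) and C3 (S) are neighbours, trans on ring B, and must be set together or one from the other. The carbinol carbon on C5 (R) is too far from them to be controlled by the ring and needs a reagent; the fourth lies in the acid and is bought. The two secondary benzylic oxygens bear different acyl groups, so they must be acylated at different times, with one masked as the ketone it comes from. The C3 ester is the fragile centre: C3 is benzylic with O1 ortho to C3a, so it ionises under acid, and loss of the C2 hydrogen turns ring B into an aromatic furan. The 2-substituted acrolein is a polymerisable Michael acceptor and the α-centre of the 2-methylbutanoate epimerises under base, so the enal must come last and no strong base may follow the second esterification. The enabling feature is the C2–C3 bond: C2 is both allylic to Cα=CH2 and bonded to O1, and C3 is a benzylic carbinol ortho to that oxygen. C2–C3 is therefore the bond an oxygen-substituted allyl metal forms when its oxygen-bearing carbon adds to an aldehyde on C3a, and an allene on O1 supplies that allyl metal while leaving a substituent on Cα.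

## Retrosynthesis

The formyl group of 19 is taken back to the methyl group of 17, so two C–H bonds of the allylic methyl are "cut". The enal is the most reactive function and would not survive a ketone reduction, so it is made last. Carrying a protected allylic alcohol instead would cost protecting-group steps. The forward oxidation must choose the methyl over the C2 methine and spare two esters.

Diester 17 is cut at the acyl C–O bond of the side-chain ester into carbinol 15 and the purchased acid 16. This removes one stereocentre from the synthetic work. The coupling must proceed with retention at the carbinol and without epimerising the acid.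

Carbinol 15 is cut at its C–H bond, back to ketone 14. The centre is remote from ring B, so a chiral reduction catalyst sets it. The ketone is also the form in which this oxygen stays masked while C3 is acylated. The reduction must leave the isopropenyl group and the C3 ester alone.

Ketone 14 comes from ketal 13 by hydrolysis. In 13 the C3–O bond is cut with inversion, giving cis alcohol 11 and acid 12. Acylation of a trans alcohol with retention would be simpler, but the ring-forming step cannot supply a trans alcohol (see below). Inverting in the same operation that brings in the acyl group costs no step. The forward reaction is an SN2 displacement at benzylic C3 from the face opposite the C2 substituent, and it must outrun elimination to the benzofuran.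

The methyl on Cα of 11 is cut off, leading to alkenylboronate 10 and a methyl electrophile. Boron is what the ring-forming step leaves on Cα, and a one-carbon cross-coupling is the shortest way to the isopropenyl group. Turning C–B directly into the formyl group would bring the enal in far too early. The coupling must tolerate the free cis hydroxyl.

Alcohol 10 is cut at C2–C3 and Cα–B, giving the achiral allene aldehyde 7 and diboron reagent 8. The neighbouring cuts are weaker. Opening O1–C2 needs a stereodefined diol derivative with a leaving group on an allylic carbon next to a benzylic one and invites benzofuran formation. Opening C3a–C3 needs an aryl anion and a labile α-oxy aldehyde. The C2–C3 cut removes ring B, both ring stereocentres and the boron at once and leaves one ring and no stereocentre. The forward reaction must add a boryl copper species to the terminal allene double bond in preference to the aldehyde, and a chiral ligand must control the attack of the oxygen-bearing allyl carbon on the aldehyde.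

An all-equatorial chair leading directly to the trans alcohol was examined and set aside. Ring A holds O1 and C3a too close for the 60° twist about the forming bond that such a chair needs. The closed transition state that remains puts Cα and the new hydroxyl on the same face, so the plan takes cis alcohol 10 as the product and corrects C3 in the acylation step.

Allene 7 is the prototropic isomer of propargyl ether 6, which is cut at O–CH2 into salicylaldehyde 4 and propargyl bromide 5. No shorter access to an aryloxyallene exists. The forward steps are an O-alkylation and a base-catalysed hydrogen shift that must stop at the allene and leave the neighbouring aldehyde untouched.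

Aldehyde 4 is cut at the bond between C3a and the formyl carbon, back to phenol 2, the dioxolane of 1. A para-substituted magnesium phenoxide formylates only ortho, so there is no regiochemical question. The ketone is masked because a free methyl ketone would condense with the aryl aldehyde under the alkoxide bases of the allene-forming and ring-forming steps, and would offer the allylcopper a second carbonyl.

## Roads not taken

Alternative 1: Ring A is cut at C3a–C7a, C4–C5 and C6–C7, leading to acetylene A3 and the acyclic 1,6-diyne A2, an ethynyl ether whose two stereocentres would come from a sugar. RhCl(PPh3)3 would join the two alkynes of A2 with A3 in a (2+2+2) cyclotrimerisation. Because the O1–C2–C3 tether is already in place, ring B forms with ring A, giving A1.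

- Merits: C2 and C3 come from the chiral pool, trans before any ring exists. Neither an asymmetric catalyst nor an inversion at C3 is needed, and in that respect this road is safer than the chosen one.
- Weak points: A1 has no carbon at C5. The acetyl group would need a later Friedel–Crafts acylation beside a benzylic MOM ether and a tertiary silyl ether, or an unsymmetrical alkyne whose orientation (C5 against C6) the catalyst has no reason to control. A2 contains a hydrolytically labile secondary alkyl ethynyl ether and is many steps from a sugar. After the key step the route still needs the MOM-to-ester exchange and a regioselective dehydration of the tertiary alcohol, then the same last four steps as the chosen plan.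
- Comparison: against chiral-pool security the chosen plan sets eleven steps, the C5 substituent present from step 1, and ring B, both stereocentres and the Cα handle formed together.

Alternative 2: Ring B is made from a six-membered ring by forming the target's O1–C2 bond and breaking an O–CMe2 bond in the trans chromanol A5. Tf2O would activate the C3 hydroxyl of A5 as a triflate leaving group. The aryl ether oxygen would displace it from the back with inversion, and the tertiary cation left behind would lose a methyl proton. The product A4 has the same structure as 14.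

- Merits: this road is shorter. A5 is within four steps of 1 and 12 by reactions of established type, and A4 would be reached about three steps earlier than 14. Epoxidation of 2,2-dimethylchromenes with (salen)MnCl catalysts is a very reliable way to set two adjacent stereocentres. The trans arrangement follows directly, with no boron, palladium, ketal or inversion.
- Weak points: the migration needs the C3 leaving group antiperiplanar to O1–C2. The trans C4 ester can also lie antiperiplanar to the same leaving group, where its carbonyl is the classical neighbouring group; it would close a dioxolanylium ion and end in cis-diol monoesters. O1, which must beat it, is a poor donor because its lone pair is drawn into a ring bearing a para acetyl group. The step also generates cations next to an easily ionised benzylic ester.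
- Comparison: the chosen plan pays three more steps and rests on an asymmetric cyclisation still to be proven on this substrate. Against that, its ring closure runs through one cyclic transition state with one possible relative configuration, not a contest between two neighbouring groups, and it keeps strong electrophiles away from the C3 ester. Alternative 2 is kept as the fallback for the key step.

Alternative 3: Ring B is cut at O1–C7a and C3a–C3. CsF would release the 3-chloroaryne A9 from silyl triflate A8. The alkoxide of the α-hydroxy aldehyde A7 would add at the carbon meta to chlorine (C7a), and the aryl anion formed ortho to chlorine (C3a) would add to the aldehyde, closing ring B to give A6.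

- Merits: convergent. Ring B and the isopropenyl group arrive in one step and C2 is bought in with A7, so no methylation and perhaps no inversion is needed. Fewer steps would follow the ring closure than in the chosen plan.
- Weak points: A7 is a β,γ-unsaturated α-hydroxy aldehyde whose stereocentre is both α to the carbonyl and allylic; the fluoride and alkoxide medium invites racemisation, alkene conjugation and self-condensation. C3 is set only by substrate control in a fast anion–carbonyl collapse with nothing favouring trans. The directing chlorine must later be removed under reducing conditions that threaten the isopropenyl group and the benzylic C–O bonds. A8 is itself a multistep tetrasubstituted arene.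
- Comparison: the chosen plan uses a stable achiral precursor four steps from 1, sets C2 and C3 together under catalyst control and carries no atom to delete later. It concedes the extra methylation step and the inversion at C3.

Key step: step 5

Assumption: (R)-2-methylbutanoic acid and both antipodes of Ph-BPE are treated as commercial, and the route is written for the cis alcohol that the closed transition state of step 5 dictates.

## Route

Step 1
Reactants: 1 4'-hydroxyacetophenone
Product: 2 4-(2-methyl-1,3-dioxolan-2-yl)phenol
Conditions: ethylene glycol, TsOH·H2O (cat.), toluene, reflux (Dean–Stark); Et3N quench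
Reagents that add atoms: ethylene glycol, OCCO
Why: Acid-catalysed ketalisation driven by azeotropic removal of water; the phenol does not interfere, and the dioxolane masks the enolisable ketone for the basic steps 3 to 6.

Step 2
Reactants: 2 4-(2-methyl-1,3-dioxolan-2-yl)phenol
Product: 4 2-hydroxy-5-(2-methyl-1,3-dioxolan-2-yl)benzaldehyde, via 2-(hydroxymethyl)-4-(2-methyl-1,3-dioxolan-2-yl)phenol 3 (not isolated)
Conditions: MgCl2, Et3N, (CH2O)n, MeCN, reflux; cold aq. NH4Cl
Reagents that add atoms: formaldehyde (as paraformaldehyde), C=O
Why: Magnesium-mediated ortho-formylation (Casnati–Skattebøl): the magnesium phenoxide delivers formaldehyde to the only free ortho-type position, and the hydroxymethyl intermediate 3 is oxidised in place by hydride transfer to a second formaldehyde. The basic medium and a weakly acidic work-up spare the ketal.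

Step 3
Reactants: 4 2-hydroxy-5-(2-methyl-1,3-dioxolan-2-yl)benzaldehyde; 5 propargyl bromide
Product: 6 5-(2-methyl-1,3-dioxolan-2-yl)-2-(prop-2-yn-1-yloxy)benzaldehyde
Conditions: K2CO3, DMF, rt
Reagents that add atoms: none
Why: Williamson ether synthesis; the phenoxide of the salicylaldehyde is alkylated on oxygen by the primary propargylic bromide in an SN2 reaction.

Step 4
Reactants: 6 5-(2-methyl-1,3-dioxolan-2-yl)-2-(prop-2-yn-1-yloxy)benzaldehyde
Product: 7 5-(2-methyl-1,3-dioxolan-2-yl)-2-(propa-1,2-dien-1-yloxy)benzaldehyde
Conditions: KOtBu (0.3 equiv), THF, 0 °C to rt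
Reagents that add atoms: none
Why: Base-catalysed propargyl-to-allenyl prototropic isomerisation of an aryl propargyl ether; the allenyl ether forms first, and substoichiometric base at low temperature stops before the 1-propynyl ether. The aldehyde has no α-hydrogen and the ketone is masked.

Step 5
Reactants: 7 5-(2-methyl-1,3-dioxolan-2-yl)-2-(propa-1,2-dien-1-yloxy)benzaldehyde; 8 bis(pinacolato)diboron
Product: 10 (2R,3R)-5-(2-methyl-1,3-dioxolan-2-yl)-2-[1-(4,4,5,5-tetramethyl-1,3,2-dioxaborolan-2-yl)ethenyl]-2,3-dihydro-1-benzofuran-3-ol, via C3-O-pinacolboryl ether of the cis alcohol 9 (not isolated)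
Conditions: CuCl (5 mol%), Ph-BPE (6 mol%; the antipode that delivers 2R,3R), NaOtBu (20 mol%), THF, 22 °C; then aq. NH4Cl
Reagents that add atoms: none
Why: CuCl, NaOtBu and the bisphosphine give a ligated copper tert-butoxide that 8 converts into the copper–boryl species, which adds across the terminal C=C of the aryloxyallene with boron going to the central carbon (the future Cα) and copper to CH2. The resulting 2-boryl allylcopper carries O1 on its γ-carbon and adds through that carbon to the ortho aldehyde, forming C2–C3 and closing ring B by a 5-exo-trig attack on the carbonyl; the copper alkoxide is borylated by 8 to give 9, which regenerates the copper–boryl species, and 9 is hydrolysed to 10 on work-up. The closest known reaction type is the copper-catalysed enantioselective borylative coupling of allenes with aldehydes through 2-boryl allylcopper species, together with its cyclising variants on allene-tethered ketones; here the two partners are tied through an aryl ether. Because ring A holds O1 and C3a two bonds apart, the torsion O1–C2–C3–C3a must stay small in the transition state, so copper can bridge the carbonyl oxygen and the allyl CH2 only when Cα and the carbonyl oxygen lie on the same face of the forming ring; a chair with O1 and C3a both equatorial, which would give the trans alcohol, is out of reach. The closed, boat-like transition state therefore fixes C2 and C3 as cis whatever the allylcopper geometry, and the absolute configuration of both follows from the aldehyde face chosen by the chiral bisphosphine–copper fragment. The step needs chemoselectivity for the allene over the aldehyde in the Cu–B addition, which faster insertion of the cumulene provides, and site selectivity for the oxygen-bearing carbon, which the tether secures because attack through CH2 would need a seven-membered ring; the ketal keeps the second carbonyl away from both copper species.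

Step 6
Reactants: 10 (2R,3R)-5-(2-methyl-1,3-dioxolan-2-yl)-2-[1-(4,4,5,5-tetramethyl-1,3,2-dioxaborolan-2-yl)ethenyl]-2,3-dihydro-1-benzofuran-3-ol
Product: 11 (2R,3R)-5-(2-methyl-1,3-dioxolan-2-yl)-2-(prop-1-en-2-yl)-2,3-dihydro-1-benzofuran-3-ol
Conditions: MeI, PdCl2(dppf) (5 mol%), K3PO4, DMF/H2O (10:1), 50 °C
Reagents that add atoms: iodomethane, CI
Why: Suzuki–Miyaura cross-coupling of an alkenyl pinacol boronate with iodomethane: oxidative addition of MeI to zerovalent palladium, base-assisted transmetalation and fast reductive elimination from the dppf complex give the isopropenyl group. The free cis hydroxyl is tolerated, and C2 and C3 are untouched.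

Step 7
Reactants: 11 (2R,3R)-5-(2-methyl-1,3-dioxolan-2-yl)-2-(prop-1-en-2-yl)-2,3-dihydro-1-benzofuran-3-ol; 12 3-methylbutanoic acid
Product: 13 (2R,3S)-5-(2-methyl-1,3-dioxolan-2-yl)-2-(prop-1-en-2-yl)-2,3-dihydro-1-benzofuran-3-yl 3-methylbutanoate
Conditions: PPh3, DIAD, THF, 0 °C to rt
Reagents that add atoms: none
Why: Mitsunobu esterification: the alkoxyphosphonium ion at C3 is displaced by the carboxylate in an SN2 reaction from the face opposite the cis isopropenyl group, so C3 is inverted from R to S and the trans ester results. Even an ionised C3 would be captured anti to the C2 substituent, so both pathways converge on 13.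

Step 8
Reactants: 13 (2R,3S)-5-(2-methyl-1,3-dioxolan-2-yl)-2-(prop-1-en-2-yl)-2,3-dihydro-1-benzofuran-3-yl 3-methylbutanoate
Product: 14 (2R,3S)-5-acetyl-2-(prop-1-en-2-yl)-2,3-dihydro-1-benzofuran-3-yl 3-methylbutanoate
Conditions: PPTS (0.2 equiv), acetone/H2O (10:1), 40 °C
Reagents that add atoms: water, O
Why: Mild acid-catalysed ketal hydrolysis; the dioxolane of a para-alkoxyaryl methyl ketone opens through a well-stabilised oxocarbenium ion under conditions too weak to ionise the C3 ester.

Step 9
Reactants: 14 (2R,3S)-5-acetyl-2-(prop-1-en-2-yl)-2,3-dihydro-1-benzofuran-3-yl 3-methylbutanoate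
Product: 15 (2R,3S)-5-[(1R)-1-hydroxyethyl]-2-(prop-1-en-2-yl)-2,3-dihydro-1-benzofuran-3-yl 3-methylbutanoate
Conditions: RuCl[(R,R)-TsDPEN](p-cymene) (1 mol%), HCO2H/Et3N (5:2), EtOAc, 30 °C
Reagents that add atoms: none
Why: Noyori asymmetric transfer hydrogenation of an aryl methyl ketone; the (R,R)-TsDPEN ruthenium hydride gives the (R)-carbinol, as it does with acetophenones, under pure catalyst control remote from ring B. Isolated alkenes and esters are not reduced.

Step 10
Reactants: 15 (2R,3S)-5-[(1R)-1-hydroxyethyl]-2-(prop-1-en-2-yl)-2,3-dihydro-1-benzofuran-3-yl 3-methylbutanoate; 16 (R)-2-methylbutanoic acid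
Product: 17 (1R)-1-[(2R,3S)-3-[(3-methylbutanoyl)oxy]-2-(prop-1-en-2-yl)-2,3-dihydro-1-benzofuran-5-yl]ethyl (2R)-2-methylbutanoate
Conditions: DCC, DMAP (0.1 equiv), CH2Cl2, 0 °C to rt
Reagents that add atoms: none
Why: Steglich esterification; the O-acylisourea of 16 acylates the secondary benzylic alcohol with retention at the carbinol carbon. Low temperature and catalytic DMAP keep the α-stereocentre of the acid intact.

Step 11
Reactants: 17 (1R)-1-[(2R,3S)-3-[(3-methylbutanoyl)oxy]-2-(prop-1-en-2-yl)-2,3-dihydro-1-benzofuran-5-yl]ethyl (2R)-2-methylbutanoate
Product: 19 (1R)-1-[(2R,3S)-3-[(3-methylbutanoyl)oxy]-2-(3-oxoprop-1-en-2-yl)-2,3-dihydro-1-benzofuran-5-yl]ethyl (2R)-2-methylbutanoate, via allylic alcohol 18 (not isolated)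
Conditions: SeO2 (0.5 equiv), tBuOOH (3 equiv), CH2Cl2, rt; then MnO2, CH2Cl2, rt
Reagents that add atoms: selenium dioxide, O=[Se]=O; tert-butyl hydroperoxide, CC(C)(C)OO
Why: Riley allylic oxidation under Sharpless conditions: the ene reaction at the terminal alkene carbon takes hydrogen from the methyl, not the hindered C2 methine, and a [2,3]-sigmatropic shift gives allylic alcohol 18 with some enal. MnO2 then oxidises the allylic alcohol selectively and converges the mixture on enal 19 without touching esters or stereocentres.

## Compound list

1 | 4'-hydroxyacetophenone | CC(=O)c1ccc(O)cc1 | starting material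
2 | 4-(2-methyl-1,3-dioxolan-2-yl)phenol | CC1(OCCO1)c1ccc(O)cc1 | intermediate
3 | 2-(hydroxymethyl)-4-(2-methyl-1,3-dioxolan-2-yl)phenol | CC1(OCCO1)c1ccc(O)c(CO)c1 | intermediate
4 | 2-hydroxy-5-(2-methyl-1,3-dioxolan-2-yl)benzaldehyde | CC1(OCCO1)c1ccc(O)c(C=O)c1 | intermediate
5 | propargyl bromide (3-bromoprop-1-yne) | C#CCBr | starting material
6 | 5-(2-methyl-1,3-dioxolan-2-yl)-2-(prop-2-yn-1-yloxy)benzaldehyde | CC1(OCCO1)c1ccc(OCC#C)c(C=O)c1 | intermediate
7 | 5-(2-methyl-1,3-dioxolan-2-yl)-2-(propa-1,2-dien-1-yloxy)benzaldehyde | CC1(OCCO1)c1ccc(OC=C=C)c(C=O)c1 | intermediate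
8 | bis(pinacolato)diboron | CC1(C)OB(OC1(C)C)B1OC(C)(C)C(C)(C)O1 | starting material
9 | 2-({(2R,3R)-5-(2-methyl-1,3-dioxolan-2-yl)-2-[1-(4,4,5,5-tetramethyl-1,3,2-dioxaborolan-2-yl)ethenyl]-2,3-dihydro-1-benzofuran-3-yl}oxy)-4,4,5,5-tetramethyl-1,3,2-dioxaborolane | C=C(B1OC(C)(C)C(C)(C)O1)[C@H]1Oc2ccc(C3(C)OCCO3)cc2[C@H]1OB1OC(C)(C)C(C)(C)O1 | intermediate
10 | (2R,3R)-5-(2-methyl-1,3-dioxolan-2-yl)-2-[1-(4,4,5,5-tetramethyl-1,3,2-dioxaborolan-2-yl)ethenyl]-2,3-dihydro-1-benzofuran-3-ol (cis) | C=C(B1OC(C)(C)C(C)(C)O1)[C@H]1Oc2ccc(C3(C)OCCO3)cc2[C@H]1O | intermediate
11 | (2R,3R)-5-(2-methyl-1,3-dioxolan-2-yl)-2-(prop-1-en-2-yl)-2,3-dihydro-1-benzofuran-3-ol (cis) | C=C(C)[C@H]1Oc2ccc(C3(C)OCCO3)cc2[C@H]1O | intermediate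
12 | 3-methylbutanoic acid | CC(C)CC(=O)O | starting material
13 | (2R,3S)-5-(2-methyl-1,3-dioxolan-2-yl)-2-(prop-1-en-2-yl)-2,3-dihydro-1-benzofuran-3-yl 3-methylbutanoate (trans) | C=C(C)[C@H]1Oc2ccc(C3(C)OCCO3)cc2[C@@H]1OC(=O)CC(C)C | intermediate
14 | (2R,3S)-5-acetyl-2-(prop-1-en-2-yl)-2,3-dihydro-1-benzofuran-3-yl 3-methylbutanoate | C=C(C)[C@H]1Oc2ccc(C(C)=O)cc2[C@@H]1OC(=O)CC(C)C | intermediate
15 | (2R,3S)-5-[(1R)-1-hydroxyethyl]-2-(prop-1-en-2-yl)-2,3-dihydro-1-benzofuran-3-yl 3-methylbutanoate | C=C(C)[C@H]1Oc2ccc([C@@H](C)O)cc2[C@@H]1OC(=O)CC(C)C | intermediate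
16 | (R)-2-methylbutanoic acid | CC[C@@H](C)C(=O)O | starting material
17 | (1R)-1-[(2R,3S)-3-[(3-methylbutanoyl)oxy]-2-(prop-1-en-2-yl)-2,3-dihydro-1-benzofuran-5-yl]ethyl (2R)-2-methylbutanoate | C=C(C)[C@H]1Oc2ccc([C@@H](C)OC(=O)[C@H](C)CC)cc2[C@@H]1OC(=O)CC(C)C | intermediate
18 | (1R)-1-[(2R,3S)-2-(3-hydroxyprop-1-en-2-yl)-3-[(3-methylbutanoyl)oxy]-2,3-dihydro-1-benzofuran-5-yl]ethyl (2R)-2-methylbutanoate | C=C(CO)[C@H]1Oc2ccc([C@@H](C)OC(=O)[C@H](C)CC)cc2[C@@H]1OC(=O)CC(C)C | intermediate
19 | (1R)-1-[(2R,3S)-3-[(3-methylbutanoyl)oxy]-2-(3-oxoprop-1-en-2-yl)-2,3-dihydro-1-benzofuran-5-yl]ethyl (2R)-2-methylbutanoate (CNP0154159.1) | C=C(C=O)[C@H]1Oc2ccc([C@@H](C)OC(=O)[C@H](C)CC)cc2[C@@H]1OC(=O)CC(C)C | target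

## Step count and least certain steps

Total: 11 steps. Longest linear sequence: 11 steps, from 1 to 19; all other inputs are purchased.

Step 5 (key step). Most likely to go wrong: borylation or reduction of the aryl aldehyde by the copper–boryl species before the allene inserts. Enantioface discrimination may also be poor, because the boat-like cyclisation transition state differs from the intermolecular chair for which the bisphosphines are known to work. Fallback: ring B is made by contraction of a chroman, setting out from 1 and 12 and returning at 14. Phenol 1 is O-alkylated with 3-chloro-3-methylbut-1-yne (K2CO3, KI, CuCl cat., acetone) to 1-{4-[(2-methylbut-3-yn-2-yl)oxy]phenyl}ethan-1-one F1. Heating (N,N-diethylaniline, 190 °C; aryl propargyl Claisen rearrangement, hydrogen shift and electrocyclisation) gives 1-(2,2-dimethyl-2H-chromen-6-yl)ethan-1-one F2. Epoxidation with the (R,R)-(salen)MnCl catalyst and NaOCl gives 1-[(3R,4R)-3,4-epoxy-2,2-dimethyl-3,4-dihydro-2H-chromen-6-yl]ethan-1-one F3. Opening at benzylic C4 with inversion by acid 12 (as its caesium salt) gives (3R,4S)-6-acetyl-3-hydroxy-2,2-dimethyl-3,4-dihydro-2H-chromen-4-yl 3-methylbutanoate F4. Tf2O with a hindered pyridine at low temperature then moves the aryl ether oxygen from C2 to C3 with inversion and loss of a methyl proton, giving 14. Participation by the C4 ester is the known hazard of this last step.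

Step 7. Most likely to go wrong: elimination across C2–C3 to the aromatic benzofuran, since in the cis alcohol the C2 hydrogen is anti to the activated oxygen, competing with slow substitution by a weakly acidic aliphatic acid. Fallback: inversion and acylation are separated, setting out from 11 and returning at 13. Mitsunobu reaction with the more acidic 4-nitrobenzoic acid gives (2R,3S)-5-(2-methyl-1,3-dioxolan-2-yl)-2-(prop-1-en-2-yl)-2,3-dihydro-1-benzofuran-3-yl 4-nitrobenzoate F5. Methanolysis (K2CO3, MeOH) frees (2R,3S)-5-(2-methyl-1,3-dioxolan-2-yl)-2-(prop-1-en-2-yl)-2,3-dihydro-1-benzofuran-3-ol F6. Acylation with 12 (DCC, DMAP) with retention gives 13.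

Step 6. Most likely to go wrong: protodeboronation of the alkenylboronate in aqueous base, or β-aryloxide elimination from the alkenylpalladium intermediate, which would open ring B. Fallback: a palladium-free Zweifel-type coupling, setting out from 10 and returning at 11. MeLi (2.2 equiv, THF, −78 °C) deprotonates the hydroxyl and forms the methyl boronate complex. I2 then triggers 1,2-migration of methyl from boron to Cα, and NaOMe induces anti-elimination of boron and iodide to give 11. No new isolable compound is made.

Step 4. Most likely to go wrong: attack of the propargyl/allenyl carbanion or of tert-butoxide on the neighbouring aldehyde, or over-isomerisation to the 1-propynyl ether. Fallback: the aldehyde is taken out of play by a redox detour, setting out from 6 and returning at 7. NaBH4 reduction gives [5-(2-methyl-1,3-dioxolan-2-yl)-2-(prop-2-yn-1-yloxy)phenyl]methanol F7. Isomerisation with excess KOtBu gives [5-(2-methyl-1,3-dioxolan-2-yl)-2-(propa-1,2-dien-1-yloxy)phenyl]methanol F8. MnO2 oxidation of the benzylic alcohol gives 7.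

Step 11. Most likely to go wrong: ene reaction at the C2 methine instead of the methyl (which would cleave ring B), acid-promoted loss of the C3 ester by seleninic acid, or over-oxidation. Fallback: halogenation then oxygen transfer, setting out from 17 and returning at 19. Ene-type allylic chlorination (Ca(OCl)2, CO2, CH2Cl2/H2O, 0 °C) gives (1R)-1-[(2R,3S)-2-(3-chloroprop-1-en-2-yl)-3-[(3-methylbutanoyl)oxy]-2,3-dihydro-1-benzofuran-5-yl]ethyl (2R)-2-methylbutanoate F9. Amine-oxide oxidation of the allylic chloride (NMO, NaHCO3, MeCN) gives 19.

## Further compounds

F1 | step 5 | 1-{4-[(2-methylbut-3-yn-2-yl)oxy]phenyl}ethan-1-one | CC(=O)c1ccc(OC(C)(C)C#C)cc1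
F2 | step 5 | 1-(2,2-dimethyl-2H-chromen-6-yl)ethan-1-one | CC(=O)c1ccc2OC(C)(C)C=Cc2c1
F3 | step 5 | 1-[(3R,4R)-3,4-epoxy-2,2-dimethyl-3,4-dihydro-2H-chromen-6-yl]ethan-1-one | CC(=O)c1ccc2OC(C)(C)[C@@H]3O[C@@H]3c2c1
F4 | step 5 | (3R,4S)-6-acetyl-3-hydroxy-2,2-dimethyl-3,4-dihydro-2H-chromen-4-yl 3-methylbutanoate | CC(=O)c1ccc2OC(C)(C)[C@H](O)[C@@H](OC(=O)CC(C)C)c2c1
F5 | step 7 | (2R,3S)-5-(2-methyl-1,3-dioxolan-2-yl)-2-(prop-1-en-2-yl)-2,3-dihydro-1-benzofuran-3-yl 4-nitrobenzoate | C=C(C)[C@H]1Oc2ccc(C3(C)OCCO3)cc2[C@@H]1OC(=O)c1ccc(cc1)[N+](=O)[O-]
F6 | step 7 | (2R,3S)-5-(2-methyl-1,3-dioxolan-2-yl)-2-(prop-1-en-2-yl)-2,3-dihydro-1-benzofuran-3-ol | C=C(C)[C@H]1Oc2ccc(C3(C)OCCO3)cc2[C@@H]1O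
F0 | step 6 | none | none
F7 | step 4 | [5-(2-methyl-1,3-dioxolan-2-yl)-2-(prop-2-yn-1-yloxy)phenyl]methanol | CC1(OCCO1)c1ccc(OCC#C)c(CO)c1
F8 | step 4 | [5-(2-methyl-1,3-dioxolan-2-yl)-2-(propa-1,2-dien-1-yloxy)phenyl]methanol | CC1(OCCO1)c1ccc(OC=C=C)c(CO)c1
F9 | step 11 | (1R)-1-[(2R,3S)-2-(3-chloroprop-1-en-2-yl)-3-[(3-methylbutanoyl)oxy]-2,3-dihydro-1-benzofuran-5-yl]ethyl (2R)-2-methylbutanoate | C=C(CCl)[C@H]1Oc2ccc([C@@H](C)OC(=O)[C@H](C)CC)cc2[C@@H]1OC(=O)CC(C)C
A1 | alternative 1 | tert-butyl({2-[(2S,3S)-3-(methoxymethoxy)-2,3-dihydro-1-benzofuran-2-yl]propan-2-yl}oxy)dimethylsilane | CC(C)(O[Si](C)(C)C(C)(C)C)[C@H]1Oc2ccccc2[C@@H]1OCOC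
A2 | alternative 1 | tert-butyl{[(3S,4S)-3-(ethynyloxy)-4-(methoxymethoxy)-2-methylhex-5-yn-2-yl]oxy}dimethylsilane | C#CO[C@H](C(C)(C)O[Si](C)(C)C(C)(C)C)[C@@H](OCOC)C#C
A3 | alternative 1 | acetylene | C#C
A4 | alternative 2 | (2R,3S)-5-acetyl-2-(prop-1-en-2-yl)-2,3-dihydro-1-benzofuran-3-yl 3-methylbutanoate | C=C(C)[C@H]1Oc2ccc(C(C)=O)cc2[C@@H]1OC(=O)CC(C)C
A5 | alternative 2 | (3R,4S)-6-acetyl-3-hydroxy-2,2-dimethyl-3,4-dihydro-2H-chromen-4-yl 3-methylbutanoate | CC(=O)c1ccc2OC(C)(C)[C@H](O)[C@@H](OC(=O)CC(C)C)c2c1
A6 | alternative 3 | (2R,3S)-4-chloro-5-(2-methyl-1,3-dioxolan-2-yl)-2-(prop-1-en-2-yl)-2,3-dihydro-1-benzofuran-3-ol | C=C(C)[C@H]1Oc2ccc(C3(C)OCCO3)c(Cl)c2[C@@H]1O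
A7 | alternative 3 | (2R)-2-hydroxy-3-methylbut-3-enal | C=C(C)[C@@H](O)C=O
A8 | alternative 3 | 3-chloro-4-(2-methyl-1,3-dioxolan-2-yl)-2-(trimethylsilyl)phenyl trifluoromethanesulfonate | CC1(OCCO1)c1ccc(OS(=O)(=O)C(F)(F)F)c([Si](C)(C)C)c1Cl
A9 | alternative 3 | 2-(2-chloro-3,4-didehydrophenyl)-2-methyl-1,3-dioxolane (the 3-chloroaryne) | CC1(OCCO1)C1=C(Cl)C#CC=C1
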